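The target is apigenin carrying a 4-hydroxybenzyl group at C8, and the route rests on cutting the bond between the benzylic CH2 and the hydroxyphenyl ring. The key step exploits the free C7–OH ortho to the C8–CH2 group on ring A of the chromen-4-one: a C8 Mannich base of apigenin loses dimethylamine to give an ortho-quinone methide (C7=O, C8=CH2), which takes up the aryl group of 4-hydroxyphenylboronic acid by boron-to-carbon 1,4-transfer. One operation thus replaces C–N by C–aryl, with ipso regiocontrol and no protecting groups. The precursor is 8-(dimethylaminomethyl)apigenin, made in one step from commercial apigenin.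

Key step: step 2

Remark (assumption): the target has no stereocentre, stereogenic axis or stereogenic double bond and is achiral, so the structure as drawn is its only stereoisomer and no stereocontrol is required.

Step 1
Reactants: 1 apigenin; 2 bis(dimethylamino)methane
Product: 3 8-[(dimethylamino)methyl]apigenin
Conditions: CH2(NMe2)2 (1.05 equiv), 1,4-dioxane, 90 °C
Reagents that add atoms: bis(dimethylamino)methane (2), CN(C)CN(C)C
Why: Mannich aminomethylation, in which the aminal should deliver a CH2NMe2 group to C8, the position known to be preferred in Mannich reactions of 5,7-dihydroxyflavones (ortho to the acidic 7-OH, para to the chelated 5-OH), while the less electron-rich B ring should stay untouched and near-stoichiometric aminal should limit 6,8-bis-aminomethylation; no stereocentre is formed.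

Step 2
Reactants: 3 8-[(dimethylamino)methyl]apigenin; 4 4-hydroxyphenylboronic acid
Product: 6 8-(4-hydroxybenzyl)apigenin, via ortho-quinone methide 5 (not isolated)
Conditions: 4 (3 equiv), degassed DMF, 110 °C, Ar sweep; then 1 M HCl
Reagents that add atoms: 4-hydroxyphenylboronic acid (4), OB(O)c1ccc(O)cc1
Why: Heating the phenolic Mannich base should expel dimethylamine (helped by N→B coordination to the boronic acid) and unmask the ortho-quinone methide 5, whose C7 carbonyl oxygen binds the boronic acid as a tetracoordinate boronate. The 4-hydroxyphenyl group should then migrate from boron to the exocyclic CH2 through a six-membered transition state, a Petasis-type 1,4-addition that restores the aromaticity of ring A and forms the CH2–aryl bond. The closest known reaction types are the thermal generation of o-quinone methides from phenolic Mannich bases and the conjugate addition of aryl boron nucleophiles to o-quinone methides. No ring is closed and no stereocentre is formed. The step needs ipso-selectivity on the incoming ring and C- over O-alkylation: the C–B bond fixes the carbon para to the OH as the migrating terminus, and phenol O-adducts of the quinone methide should revert on heating whereas C–C bond formation is irreversible. Competing attack by C6 of a second flavone should be limited by the intramolecular aryl delivery and the excess of 4.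

Compound list
1 | apigenin (5,7-dihydroxy-2-(4-hydroxyphenyl)-4H-chromen-4-one) | O=c1cc(-c2ccc(O)cc2)oc2cc(O)cc(O)c12 | starting material
2 | bis(dimethylamino)methane (N,N,N',N'-tetramethylmethanediamine) | CN(C)CN(C)C | starting material
3 | 8-[(dimethylamino)methyl]apigenin (8-[(dimethylamino)methyl]-5,7-dihydroxy-2-(4-hydroxyphenyl)-4H-chromen-4-one) | CN(C)Cc1c(O)cc(O)c2c(=O)cc(-c3ccc(O)cc3)oc12 | intermediate
4 | 4-hydroxyphenylboronic acid | OB(O)c1ccc(O)cc1 | starting material
5 | ortho-quinone methide (5-hydroxy-2-(4-hydroxyphenyl)-8-methylidene-4H-chromene-4,7(8H)-dione) | C=C1C(=O)C=C(O)C2=C1OC(c1ccc(O)cc1)=CC2=O | intermediate (not isolated)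
6 | 8-(4-hydroxybenzyl)apigenin (5,7-dihydroxy-8-[(4-hydroxyphenyl)methyl]-2-(4-hydroxyphenyl)-4H-chromen-4-one) | O=c1cc(-c2ccc(O)cc2)oc2c(Cc3ccc(O)cc3)c(O)cc(O)c12 | target

Total step count: 2
Longest linear sequence: 2 steps (1 → 3 → 6)

Steps most likely to fail (the route has only two steps, so both are ranked, the riskier first)

Step 2. What may go wrong: protodeboronation of the electron-rich boronic acid before aryl transfer, and self-condensation of the quinone methide with the nucleophilic C6 of a second flavone. The fallback sets out from 3 and comes back to the route at 6. It forms the same CH2–aryl bond by a palladium-catalysed cross-coupling on a protected substrate, so that no free quinone methide and no nucleophilic A ring are present. Heating 3 in acetic anhydride with NaOAc (120 °C) should acetolyse the Mannich base and acetylate the three phenols, giving [5,7-diacetoxy-2-(4-acetoxyphenyl)-4-oxo-4H-chromen-8-yl]methyl acetate F1. A benzylic Suzuki–Miyaura coupling of F1 with 4 ([Pd(allyl)Cl]2, 1,5-bis(diphenylphosphino)pentane, K2CO3, t-AmOH, 80 °C) should then give 4-[5,7-diacetoxy-8-(4-hydroxybenzyl)-4-oxo-4H-chromen-2-yl]phenyl acetate F2. Partial loss of aryl acetates at this stage would not matter, because K2CO3 in MeOH at room temperature should finally remove all acetates to give 6.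

Step 1. What may go wrong: loss of regiocontrol, with aminomethylation at C6 instead of C8 or at both positions. The fallback sets out from 1 and comes back to the route at 3. It fixes the position through a carbon–halogen bond instead of relying on the Mannich regiochemistry. Exhaustive methylation of 1 (MeI, K2CO3, DMF, 60 °C) should give 4',5,7-tri-O-methylapigenin F3. With the 5-oxygen methylated, electrophilic iodination (I2, CF3CO2Ag, CH2Cl2, room temperature), which is known to go to C8 in 5,7-dimethoxyflavones, should give 8-iodo-5,7-dimethoxy-2-(4-methoxyphenyl)-4H-chromen-4-one F4. A Suzuki–Miyaura aminomethylation of F4 with potassium (dimethylaminomethyl)trifluoroborate (Pd(OAc)2, XPhos, Cs2CO3, THF/H2O, 80 °C) should give 8-[(dimethylamino)methyl]-5,7-dimethoxy-2-(4-methoxyphenyl)-4H-chromen-4-one F5. Cleavage of the three methyl ethers with excess BBr3 (CH2Cl2, −78 °C to room temperature, then MeOH and neutralisation) should return 3.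

Further compounds
F1 | step 2 | [5,7-diacetoxy-2-(4-acetoxyphenyl)-4-oxo-4H-chromen-8-yl]methyl acetate | CC(=O)OCc1c(OC(C)=O)cc(OC(C)=O)c2c(=O)cc(-c3ccc(OC(C)=O)cc3)oc12
F2 | step 2 | 4-[5,7-diacetoxy-8-(4-hydroxybenzyl)-4-oxo-4H-chromen-2-yl]phenyl acetate | CC(=O)Oc1cc(OC(C)=O)c2c(=O)cc(-c3ccc(OC(C)=O)cc3)oc2c1Cc1ccc(O)cc1
F3 | step 1 | 4',5,7-tri-O-methylapigenin (5,7-dimethoxy-2-(4-methoxyphenyl)-4H-chromen-4-one) | COc1ccc(-c2cc(=O)c3c(OC)cc(OC)cc3o2)cc1
F4 | step 1 | 8-iodo-5,7-dimethoxy-2-(4-methoxyphenyl)-4H-chromen-4-one | COc1ccc(-c2cc(=O)c3c(OC)cc(OC)c(I)c3o2)cc1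
F5 | step 1 | 8-[(dimethylamino)methyl]-5,7-dimethoxy-2-(4-methoxyphenyl)-4H-chromen-4-one | COc1ccc(-c2cc(=O)c3c(OC)cc(OC)c(CN(C)C)c3o2)cc1
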